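**Plan**

- Retrosynthesis first removes the fourteen O-methyl groups and the two carboxyl groups on ring A, then opens ring A at its 2,3 and 5,6 carbon–carbon bonds. Ring A is a phloroglucinol whose ether carbon (carbon 1) lies between the hydroxylated carbons 2 and 6, with carbon 4 hydroxylated too, so the crowded aryl–oxygen bond at carbon 1 can be made earlier on an sp3 malonate carbon.
- The bond from carbon 1 of ring A to the bridging oxygen is cut next (phenoxide plus chloromalonate), leaving the permethylated phenol of rings B to G.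
- The hexamer is cut at its five diaryl ether bonds (rings G/F, F/E, E/D, D/C and C/B), each at carbon 4 of the inner ring (carbon 2 for ring D), para or ortho to a formyl group that later becomes the next phenol.
- Forward: the chain grows G → F → E → D → C → B by five rounds of C–O arylation and Baeyer–Villiger oxidation. The ring B phenol is then alkylated by the malonate, ring A (the only ring built de novo) is closed, the esters are removed and all methyl ethers are cleaved.
- Stereochemistry: the target has no stereocentre, so nothing has to be set or protected.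

Key step: step 12

Remark: the diaryl ether axes are taken to rotate freely (no atropisomers), and 4-fluoro-3,5-dimethoxybenzaldehyde is taken to be a catalogue compound.

Shorthand used in names (all groups permethylated, rings lettered A to G along the chain):
- Ar2O = 3,5-dimethoxy-4-(3,4,5-trimethoxyphenoxy)phenoxy (rings F–G)
- Ar3O = 3,5-dimethoxy-4-(Ar2O)phenoxy (rings E–G)
- Ar4O = 3,4,5-trimethoxy-2-(Ar3O)phenoxy (rings D–G, bound through carbon 1 of ring D; Ar3O sits on carbon 2 of ring D)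
- Ar5O = 3,5-dimethoxy-4-(Ar4O)phenoxy (rings C–G)
- Ar6O = 3,5-dimethoxy-4-(Ar5O)phenoxy (rings B–G)

**Route**

Step 1
Reactants: 1 3,4,5-trimethoxyphenol (ring G); 2 4-fluoro-3,5-dimethoxybenzaldehyde
Product: 3 3,5-dimethoxy-4-(3,4,5-trimethoxyphenoxy)benzaldehyde (rings F–G aldehyde)
Conditions: K2CO3, DMSO, 120 °C, N2
Reagents that add atoms: none
Why: SNAr (addition–elimination), in which the para-formyl group stabilises the Meisenheimer adduct and fluoride is the best leaving group for this mechanism, so the unhindered phenoxide of 1 should displace it at carbon 4 despite the two flanking methoxy groups.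

Step 2
Reactants: 3 3,5-dimethoxy-4-(3,4,5-trimethoxyphenoxy)benzaldehyde
Product: 5 3,5-dimethoxy-4-(3,4,5-trimethoxyphenoxy)phenol (rings F–G phenol), via aryl formate 4 (not isolated)
Conditions: mCPBA, CH2Cl2, 0 °C to rt; aq. Na2SO3/NaHCO3 wash; then K2CO3 (cat.), MeOH, rt
Reagents that add atoms: mCPBA (3-chloroperoxybenzoic acid), O=C(OO)c1cccc(Cl)c1
Why: Baeyer–Villiger oxidation, in which the electron-rich aryl group should migrate in preference to hydride in the Criegee intermediate, followed by mild methanolysis of the aryl formate that leaves methyl and diaryl ethers untouched.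

Step 3
Reactants: 5 3,5-dimethoxy-4-(3,4,5-trimethoxyphenoxy)phenol; 2 4-fluoro-3,5-dimethoxybenzaldehyde
Product: 6 3,5-dimethoxy-4-(Ar2O)benzaldehyde (rings E–G aldehyde)
Conditions: K2CO3, DMSO, 120 °C, N2
Reagents that add atoms: none
Why: SNAr as in step 1; the phenoxide oxygen of 5 again carries only hydrogen at both ortho positions, and the only aryloxy group activated for exchange in the product is the one just introduced, so the inner ethers cannot scramble.

Step 4
Reactants: 6 3,5-dimethoxy-4-(Ar2O)benzaldehyde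
Product: 8 3,5-dimethoxy-4-(Ar2O)phenol (rings E–G phenol with the free OH on ring E), via aryl formate 7 (not isolated)
Conditions: mCPBA, CH2Cl2, 0 °C to rt; aq. Na2SO3/NaHCO3 wash; then K2CO3 (cat.), MeOH, rt
Reagents that add atoms: mCPBA (3-chloroperoxybenzoic acid), O=C(OO)c1cccc(Cl)c1
Why: Baeyer–Villiger oxidation with aryl migration as in step 2, the para-aryloxy and meta-methoxy pattern being the same as in 3.

Step 5
Reactants: 8 3,5-dimethoxy-4-(Ar2O)phenol; 9 2-bromo-3,4,5-trimethoxybenzaldehyde (ring D)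
Product: 10 3,4,5-trimethoxy-2-(Ar3O)benzaldehyde (rings D–G aldehyde with the formyl group on carbon 1 of ring D)
Conditions: CuI (10 mol %), N,N-dimethylglycine hydrochloride (30 mol %), Cs2CO3, 1,4-dioxane, 100 °C, Ar
Reagents that add atoms: none
Why: Ullmann diaryl ether coupling, in which the ortho-formyl group activates the C–Br bond towards monovalent copper, as is well established for 2-bromo-3,4,5-trimethoxybenzoyl electrophiles, while the phenol 8 has two free ortho positions.

Step 6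
Reactants: 10 3,4,5-trimethoxy-2-(Ar3O)benzaldehyde
Product: 12 3,4,5-trimethoxy-2-(Ar3O)phenol (rings D–G phenol with the free OH on carbon 1 of ring D), via aryl formate 11 (not isolated)
Conditions: mCPBA, CH2Cl2, 0 °C to rt; aq. Na2SO3/NaHCO3 wash; then K2CO3 (cat.), MeOH, rt
Reagents that add atoms: mCPBA (3-chloroperoxybenzoic acid), O=C(OO)c1cccc(Cl)c1
Why: Baeyer–Villiger oxidation, here especially favourable because the migrating ring D carbon has an ortho-aryloxy and a para-methoxy donor.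

Step 7
Reactants: 12 3,4,5-trimethoxy-2-(Ar3O)phenol; 2 4-fluoro-3,5-dimethoxybenzaldehyde
Product: 13 3,5-dimethoxy-4-(Ar4O)benzaldehyde (rings C–G aldehyde)
Conditions: Cs2CO3, DMSO, 130 °C, N2
Reagents that add atoms: none
Why: SNAr on the formyl-activated fluoride as in step 1, run with the more dissociated cesium phenoxide and at higher temperature because the phenoxide oxygen on ring D now has one ortho substituent.

Step 8
Reactants: 13 3,5-dimethoxy-4-(Ar4O)benzaldehyde
Product: 15 3,5-dimethoxy-4-(Ar4O)phenol (rings C–G phenol with the free OH on ring C), via aryl formate 14 (not isolated)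
Conditions: mCPBA, CH2Cl2, 0 °C to rt; aq. Na2SO3/NaHCO3 wash; then K2CO3 (cat.), MeOH, rt
Reagents that add atoms: mCPBA (3-chloroperoxybenzoic acid), O=C(OO)c1cccc(Cl)c1
Why: Baeyer–Villiger oxidation with aryl migration, the same transformation as steps 2 and 4 on the same aldehyde substitution pattern.

Step 9
Reactants: 15 3,5-dimethoxy-4-(Ar4O)phenol; 2 4-fluoro-3,5-dimethoxybenzaldehyde
Product: 16 3,5-dimethoxy-4-(Ar5O)benzaldehyde (rings B–G aldehyde)
Conditions: K2CO3, DMSO, 120 °C, N2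
Reagents that add atoms: none
Why: SNAr as in steps 1 and 3, the ring C phenoxide again being unhindered at both ortho positions.

Step 10
Reactants: 16 3,5-dimethoxy-4-(Ar5O)benzaldehyde
Product: 18 3,5-dimethoxy-4-(Ar5O)phenol (rings B–G phenol with the free OH on ring B), via aryl formate 17 (not isolated)
Conditions: mCPBA, CH2Cl2, 0 °C to rt; aq. Na2SO3/NaHCO3 wash; then K2CO3 (cat.), MeOH, rt
Reagents that add atoms: mCPBA (3-chloroperoxybenzoic acid), O=C(OO)c1cccc(Cl)c1
Why: Baeyer–Villiger oxidation with aryl migration and formate methanolysis, as in the earlier cycles.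

Step 11
Reactants: 18 3,5-dimethoxy-4-(Ar5O)phenol; 19 dimethyl chloromalonate
Product: 20 dimethyl 2-(Ar6O)malonate
Conditions: K2CO3, acetone, reflux, N2
Reagents that add atoms: none
Why: Williamson ether synthesis (SN2) at the doubly activated secondary chloride, the chloride being chosen over the bromide because electron-rich phenoxides tend to attack the bromine of bromomalonates and become ring-brominated.

Step 12
Reactants: 20 dimethyl 2-(Ar6O)malonate; 21 dimethyl 3-oxoglutarate
Product: 23 dimethyl 2,4,6-trihydroxy-5-(Ar6O)benzene-1,3-dicarboxylate, via open-chain triester 22 (not isolated)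
Conditions: NaOMe (excess), MeOH then toluene, 65 to 100 °C, slow addition of 21 (3 equiv), Ar; then aq. HCl
Reagents that add atoms: none
Why: Methoxide forms the enolate of 21, which attacks one ester of 20 in a crossed Claisen condensation to give 22 (new bond between carbons 2 and 3 of ring A); the remaining CH2 of 22 then attacks the second malonate ester in a Dieckmann-type closure (new bond between carbons 5 and 6 of ring A), a 6-(enolendo)-exo-trig cyclisation that forms ring A. Loss of two methoxides and threefold enolisation should give the aromatic triol, whose polyphenolate is the thermodynamic sink under equilibrating alkoxide conditions. The closest known reactions are the classical malonate–acetonedicarboxylate condensation to phloroglucinol carboxylates and the double acylation of amidines by aryloxymalonates under NaOMe to give 5-aryloxy-4,6-dihydroxypyrimidines. No stereocentre is formed, and because the malonate is symmetric and ring A has a mirror plane through its carbons 1 and 4 there is no regiochemical question. The step needs C- over O-acylation and cross- over self-condensation of 21: a pyranone from O-acylation would be reopened by methoxide and drain to the arene, and self-condensation is held back by adding 21 slowly to the malonate, whose esters are inductively activated by the aryloxy oxygen on the central carbon.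

Step 13
Reactants: 23 dimethyl 2,4,6-trihydroxy-5-(Ar6O)benzene-1,3-dicarboxylate
Product: 25 2-(Ar6O)benzene-1,3,5-triol, via diacid 24 (not isolated)
Conditions: KOH, H2O/MeOH (degassed), reflux, Ar; then HCl to pH 1, 60 °C
Reagents that add atoms: none
Why: Ester saponification followed by decarboxylation, since 2,4,6-trihydroxybenzoic acids lose CO2 readily on warming in acid through their keto tautomers (β-keto acid pathway), while aryl methyl and diaryl ethers are inert to aqueous hydroxide.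

Step 14
Reactants: 25 2-(Ar6O)benzene-1,3,5-triol
Product: 26 CNP0304148.0 (target)
Conditions: BBr3 (large excess), CH2Cl2, −78 °C to rt, Ar; then H2O, 0 °C
Reagents that add atoms: none
Why: Lewis acid-mediated cleavage of aryl methyl ethers with BBr3, which should convert each of the fourteen OMe groups into an aryloxyborane and MeBr without breaking diaryl ether bonds, hydrolysis then releasing the free phenols.

**Compound list**

1 | 3,4,5-trimethoxyphenol | COc1cc(O)cc(OC)c1OC | starting material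
2 | 4-fluoro-3,5-dimethoxybenzaldehyde | O=Cc1cc(OC)c(F)c(OC)c1 | starting material
3 | 3,5-dimethoxy-4-(3,4,5-trimethoxyphenoxy)benzaldehyde | O=Cc1cc(OC)c(Oc2cc(OC)c(OC)c(OC)c2)c(OC)c1 | intermediate
4 | 3,5-dimethoxy-4-(3,4,5-trimethoxyphenoxy)phenyl formate | O=COc1cc(OC)c(Oc2cc(OC)c(OC)c(OC)c2)c(OC)c1 | intermediate
5 | 3,5-dimethoxy-4-(3,4,5-trimethoxyphenoxy)phenol | Oc1cc(OC)c(Oc2cc(OC)c(OC)c(OC)c2)c(OC)c1 | intermediate
6 | 3,5-dimethoxy-4-(Ar2O)benzaldehyde | O=Cc1cc(OC)c(Oc2cc(OC)c(Oc3cc(OC)c(OC)c(OC)c3)c(OC)c2)c(OC)c1 | intermediate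
7 | 3,5-dimethoxy-4-(Ar2O)phenyl formate | O=COc1cc(OC)c(Oc2cc(OC)c(Oc3cc(OC)c(OC)c(OC)c3)c(OC)c2)c(OC)c1 | intermediate
8 | 3,5-dimethoxy-4-(Ar2O)phenol | Oc1cc(OC)c(Oc2cc(OC)c(Oc3cc(OC)c(OC)c(OC)c3)c(OC)c2)c(OC)c1 | intermediate
9 | 2-bromo-3,4,5-trimethoxybenzaldehyde | O=Cc1cc(OC)c(OC)c(OC)c1Br | starting material
10 | 3,4,5-trimethoxy-2-(Ar3O)benzaldehyde | O=Cc1cc(OC)c(OC)c(OC)c1Oc1cc(OC)c(Oc2cc(OC)c(Oc3cc(OC)c(OC)c(OC)c3)c(OC)c2)c(OC)c1 | intermediate
11 | 3,4,5-trimethoxy-2-(Ar3O)phenyl formate | O=COc1cc(OC)c(OC)c(OC)c1Oc1cc(OC)c(Oc2cc(OC)c(Oc3cc(OC)c(OC)c(OC)c3)c(OC)c2)c(OC)c1 | intermediate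
12 | 3,4,5-trimethoxy-2-(Ar3O)phenol | Oc1cc(OC)c(OC)c(OC)c1Oc1cc(OC)c(Oc2cc(OC)c(Oc3cc(OC)c(OC)c(OC)c3)c(OC)c2)c(OC)c1 | intermediate
13 | 3,5-dimethoxy-4-(Ar4O)benzaldehyde | O=Cc1cc(OC)c(Oc2cc(OC)c(OC)c(OC)c2Oc2cc(OC)c(Oc3cc(OC)c(Oc4cc(OC)c(OC)c(OC)c4)c(OC)c3)c(OC)c2)c(OC)c1 | intermediate
14 | 3,5-dimethoxy-4-(Ar4O)phenyl formate | O=COc1cc(OC)c(Oc2cc(OC)c(OC)c(OC)c2Oc2cc(OC)c(Oc3cc(OC)c(Oc4cc(OC)c(OC)c(OC)c4)c(OC)c3)c(OC)c2)c(OC)c1 | intermediate
15 | 3,5-dimethoxy-4-(Ar4O)phenol | Oc1cc(OC)c(Oc2cc(OC)c(OC)c(OC)c2Oc2cc(OC)c(Oc3cc(OC)c(Oc4cc(OC)c(OC)c(OC)c4)c(OC)c3)c(OC)c2)c(OC)c1 | intermediate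
16 | 3,5-dimethoxy-4-(Ar5O)benzaldehyde | O=Cc1cc(OC)c(Oc2cc(OC)c(Oc3cc(OC)c(OC)c(OC)c3Oc3cc(OC)c(Oc4cc(OC)c(Oc5cc(OC)c(OC)c(OC)c5)c(OC)c4)c(OC)c3)c(OC)c2)c(OC)c1 | intermediate
17 | 3,5-dimethoxy-4-(Ar5O)phenyl formate | O=COc1cc(OC)c(Oc2cc(OC)c(Oc3cc(OC)c(OC)c(OC)c3Oc3cc(OC)c(Oc4cc(OC)c(Oc5cc(OC)c(OC)c(OC)c5)c(OC)c4)c(OC)c3)c(OC)c2)c(OC)c1 | intermediate
18 | 3,5-dimethoxy-4-(Ar5O)phenol (hexamer phenol, rings B–G) | Oc1cc(OC)c(Oc2cc(OC)c(Oc3cc(OC)c(OC)c(OC)c3Oc3cc(OC)c(Oc4cc(OC)c(Oc5cc(OC)c(OC)c(OC)c5)c(OC)c4)c(OC)c3)c(OC)c2)c(OC)c1 | intermediate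
19 | dimethyl chloromalonate | COC(=O)C(Cl)C(=O)OC | starting material
20 | dimethyl 2-(Ar6O)malonate | COC(=O)C(Oc1cc(OC)c(Oc2cc(OC)c(Oc3cc(OC)c(OC)c(OC)c3Oc3cc(OC)c(Oc4cc(OC)c(Oc5cc(OC)c(OC)c(OC)c5)c(OC)c4)c(OC)c3)c(OC)c2)c(OC)c1)C(=O)OC | intermediate
21 | dimethyl 3-oxoglutarate | COC(=O)CC(=O)CC(=O)OC | starting material
22 | dimethyl 2-(Ar6O)-4-(methoxycarbonyl)-3,5-dioxoheptanedioate | COC(=O)CC(=O)C(C(=O)OC)C(=O)C(Oc1cc(OC)c(Oc2cc(OC)c(Oc3cc(OC)c(OC)c(OC)c3Oc3cc(OC)c(Oc4cc(OC)c(Oc5cc(OC)c(OC)c(OC)c5)c(OC)c4)c(OC)c3)c(OC)c2)c(OC)c1)C(=O)OC | intermediate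
23 | dimethyl 2,4,6-trihydroxy-5-(Ar6O)benzene-1,3-dicarboxylate | COC(=O)c1c(O)c(Oc2cc(OC)c(Oc3cc(OC)c(Oc4cc(OC)c(OC)c(OC)c4Oc4cc(OC)c(Oc5cc(OC)c(Oc6cc(OC)c(OC)c(OC)c6)c(OC)c5)c(OC)c4)c(OC)c3)c(OC)c2)c(O)c(C(=O)OC)c1O | intermediate
24 | 2,4,6-trihydroxy-5-(Ar6O)benzene-1,3-dicarboxylic acid | OC(=O)c1c(O)c(Oc2cc(OC)c(Oc3cc(OC)c(Oc4cc(OC)c(OC)c(OC)c4Oc4cc(OC)c(Oc5cc(OC)c(Oc6cc(OC)c(OC)c(OC)c6)c(OC)c5)c(OC)c4)c(OC)c3)c(OC)c2)c(O)c(C(=O)O)c1O | intermediate
25 | 2-(Ar6O)benzene-1,3,5-triol | Oc1cc(O)c(Oc2cc(OC)c(Oc3cc(OC)c(Oc4cc(OC)c(OC)c(OC)c4Oc4cc(OC)c(Oc5cc(OC)c(Oc6cc(OC)c(OC)c(OC)c6)c(OC)c5)c(OC)c4)c(OC)c3)c(OC)c2)c(O)c1 | intermediate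
26 | CNP0304148.0, 2-[3,5-dihydroxy-4-(3,5-dihydroxy-4-{3,4,5-trihydroxy-2-[3,5-dihydroxy-4-(3,5-dihydroxy-4-(3,4,5-trihydroxyphenoxy)phenoxy)phenoxy]phenoxy}phenoxy)phenoxy]benzene-1,3,5-triol | Oc1cc(O)c(Oc2cc(O)c(Oc3cc(O)c(Oc4cc(O)c(O)c(O)c4Oc4cc(O)c(Oc5cc(O)c(Oc6cc(O)c(O)c(O)c6)c(O)c5)c(O)c4)c(O)c3)c(O)c2)c(O)c1 | target

**Count**

Total steps: 14. Longest linear sequence: 14 steps (from 1 to 26).

**Steps most likely to fail**

Step 12 (ring A closure). Self-condensation of the oxoglutarate may outrun the crossed Claisen reaction, and enolisation of the aryloxymalonate may quench the electrophilicity of its esters, so that the hexamer is recovered or degraded by loss of a methoxycarbonyl group. The fallback sets out from 18 and comes back to the route at 26, and installs ring A as a preformed arene by one more round of the chain extension already in use. SNAr of 18 with 2 (K2CO3, DMSO, 120 °C) should give 3,5-dimethoxy-4-(Ar6O)benzaldehyde F1. Baeyer–Villiger oxidation with mCPBA should give 3,5-dimethoxy-4-(Ar6O)phenyl formate F2, which is methanolysed without isolation to 3,5-dimethoxy-4-(Ar6O)phenol F3. Its new ring carries the oxygen pattern of ring A (ether carbon flanked by two oxygens, third oxygen para), so BBr3 cleavage of all sixteen methyl ethers should give 26.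

Step 7 (ether between rings D and C). Addition of the ortho-substituted ring D phenoxide to a fluoride carbon flanked by two methoxy groups may be too slow, with the aldehyde decomposing on prolonged heating. The fallback sets out from 12 and returns at 13, and changes both electrophile and mechanism: copper-catalysed Ullmann coupling of 12 with commercial 4-bromo-3,5-dimethoxybenzaldehyde (CuI, picolinic acid, K3PO4, DMSO, 100 °C). The C–O bond then forms by oxidative addition and reductive elimination at copper, not through a Meisenheimer adduct, and the para-formyl group still activates the halide. No compound outside the list is made (entry F0). The same switch is available for steps 1, 3 and 9.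

Step 14 (global demethylation). Partially demethylated aryloxyboranes may precipitate and stop the cleavage short, and the free polyphenol may oxidise in air during isolation. The fallback sets out from 25 and returns at 26, and isolates the product through a protected derivative. After the BBr3 treatment and quench, the crude polyphenol is acetylated at once (Ac2O, pyridine) to the heptadecaacetate of 26 F4, which is stable to air and can be chromatographed free of partially methylated congeners. Acid-catalysed methanolysis (HCl cat., degassed MeOH, rt) should then release 26 without exposure to base.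

**Further compounds**

F1 | step 12 | 3,5-dimethoxy-4-(Ar6O)benzaldehyde | O=Cc1cc(OC)c(Oc2cc(OC)c(Oc3cc(OC)c(Oc4cc(OC)c(OC)c(OC)c4Oc4cc(OC)c(Oc5cc(OC)c(Oc6cc(OC)c(OC)c(OC)c6)c(OC)c5)c(OC)c4)c(OC)c3)c(OC)c2)c(OC)c1
F2 | step 12 | 3,5-dimethoxy-4-(Ar6O)phenyl formate | O=COc1cc(OC)c(Oc2cc(OC)c(Oc3cc(OC)c(Oc4cc(OC)c(OC)c(OC)c4Oc4cc(OC)c(Oc5cc(OC)c(Oc6cc(OC)c(OC)c(OC)c6)c(OC)c5)c(OC)c4)c(OC)c3)c(OC)c2)c(OC)c1
F3 | step 12 | 3,5-dimethoxy-4-(Ar6O)phenol | Oc1cc(OC)c(Oc2cc(OC)c(Oc3cc(OC)c(Oc4cc(OC)c(OC)c(OC)c4Oc4cc(OC)c(Oc5cc(OC)c(Oc6cc(OC)c(OC)c(OC)c6)c(OC)c5)c(OC)c4)c(OC)c3)c(OC)c2)c(OC)c1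
F0 | step 7 | none | none
F4 | step 14 | heptadecaacetate of 26 | CC(=O)Oc1cc(OC(C)=O)c(Oc2cc(OC(C)=O)c(Oc3cc(OC(C)=O)c(Oc4cc(OC(C)=O)c(OC(C)=O)c(OC(C)=O)c4Oc4cc(OC(C)=O)c(Oc5cc(OC(C)=O)c(Oc6cc(OC(C)=O)c(OC(C)=O)c(OC(C)=O)c6)c(OC(C)=O)c5)c(OC(C)=O)c4)c(OC(C)=O)c3)c(OC(C)=O)c2)c(OC(C)=O)c1
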